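Readings and results were generated by integration for substances that don't exist; scatter was added.

A small charge of reagent gave the first clue. Friday's flask held 0.11 M of reagent against 0.20 M of substrate, and its substrate stopped near 45.4%. That meant 0.109 M was consumed, about the reagent charge, so I took the two to combine one to one.

| setting | Monday's | Friday's | east | south | north | south-east |
|---|---|---|---|---|---|---|
| substrate | 0.050 M | 0.20 M | 0.10 M | 0.10 M | 0.10 M | 0.10 M |
| reagent | 0.11 M | 0.11 M | 0.110 M | 0.110 M | 0.110 M | 0.110 M |
| temperature | −11 °C | 30 °C | 20 °C | 45 °C | −30 °C | −5 °C |
| remark | run made earlier | run made earlier |  |  |  |  |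
| time |  |  | 20 min | 20 min | 20 min | 20 min |

| run | time / min | product / % | substrate / % |
|---|---|---|---|
| Monday's | 8.00 | 0.2 | 0 |
| Monday's | 12.0 | 1.7 | 0.4 |
| Monday's | 20.0 | 4.6 | 0 |
| Monday's | 40.0 | 6.7 | 0 |
| Monday's | 60.0 | 11.6 | 0 |
| Monday's | 90.0 | 15.2 | 0.8 |
| Friday's | 1.00 | 7.3 | 44.4 |
| Friday's | 1.50 | 9.3 | 45.4 |
| Friday's | 2.50 | 10.8 | 45.0 |
| Friday's | 5.00 | 10.7 | 45.4 |
| Friday's | 8.00 | 11.7 | 44.7 |
| Friday's | 12.0 | 10.7 | 45.3 |

(readings scatter by 0.5 percentage points)



* which flask leads in amount of product, in percent of the substrate charged ("all alike" within 1.5 percentage points) (east / south / north / south-east / all alike)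
* how much product is there at the end, in percent of the substrate charged: east
* how much product is there at the end, in percent of the substrate charged: south
* how much product is there at the end, in percent of the substrate charged: north
* how much product is there at the end, in percent of the substrate charged: south-east

I built the flask one process at a time. First came the combination by itself. East, south, north and south-east each held 0.10 M of substrate against 0.110 M of reagent, so substrate was the limiting reagent. If the consumed substrate had passed straight to product, product would have reached 100%.

Monday's readings added the second process. At 8.00 min its substrate read 0% and its product 0.2%, so the consumed substrate stood in a form I could not read. Product grew from that form slowly. Monday's flask, at −11 °C, had less product after 20.0 min than Friday's flask, at 30 °C, had after 1.00 min.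

Friday's readings added the third process, a stop. From 2.50 min on, its product averaged 11.0% of the charge, with 54.9% consumed. I named the plateau share: flat-stretch product divided by substrate consumed. Friday's reading gave 20.0%.

Monday's product was still rising at 15.2%, which hinted that the share might be larger in the cold. So I set east a little above 20.0% and south a little below it. South-east I put between Monday's 4.6% and 20.0%, still rising, and north below 4.6%.

The forecast named east as leader, with 23% there, 17% in south, 0.3% in north and 7% in south-east: “East should lead, though the selectivity trend is uncertain.”

The flasks gave 25.2% in east, 12.9% in south, 0.0413% in north and 11.7% in south-east, so east led.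

    intermediate B ⇌ product (K = 0.940, k = 0.0230 /s, Ea = 87.0 kJ/mol, ΔH = −2.00 kJ/mol)
    intermediate B ⇌ intermediate A (K = 1.70, k = 0.00680 /s, Ea = 85.0 kJ/mol, ΔH = 33.0 kJ/mol)
    substrate + reagent → intermediate B (k = 0.0520 /M/s, Ea = 54.0 kJ/mol)
    substrate + reagent → intermediate A (k = 2.30 /M/s, Ea = 53.0 kJ/mol)
    reagent + intermediate B ⇌ intermediate C (K = 12.0 /M, k = 0.230 /M/s, Ea = 45.0 kJ/mol, ΔH = −30.0 kJ/mol)
    (constants at 20 °C)

East's product read 24.7% at 10.0 min and 25.2% at 200 min, with 0% of its substrate left, so its plateau share was 25.2%. South's product also held still, and with 0% of its substrate left, its share was 12.9%, lower than east's. South's plateau exists because product returns to intermediate B. In the south run with that return taken away, product went from 12.9% to 100%.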